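Everything rests on the C5–C6 bond of the docosyl chain (numbered from the ester oxygen), treated as a masked alkene. The key step exploits that both atoms are plain CH2 groups, remote from the ester and the 2,3-dihydroxyphenyl ring, and that each half plus one carbon is an even-numbered terminal olefin. Unprotected 2,3-dihydroxybenzoic acid is alkylated at the carboxylate with 6-bromohex-1-ene; ruthenium-catalysed cross-metathesis of the resulting hex-5-en-1-yl ester with the commodity α-olefin octadec-1-ene should then forge C5=C6 with loss of ethene, uniting both halves in one operation. Hydrogenation finally erases the alkene and its geometry; no protecting group is used.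

Key step: step 2

Remark: the target has no stereocentre and no stereogenic double bond, so it is achiral and the question of a single enantiomer does not arise; the only stereochemical element on the route, the E/Z geometry of the metathesis product, is removed by the final hydrogenation.

Step 1
Reactants: 1 2,3-dihydroxybenzoic acid; 2 6-bromohex-1-ene
Product: 3 hex-5-en-1-yl 2,3-dihydroxybenzoate
Conditions: KHCO3 (1.1 equiv), DMF, 50 °C, N2
Reagents that add atoms: none
Why: Carboxylate O-alkylation (SN2): bicarbonate deprotonates only the carboxylic acid, which is several pKa units more acidic than the C3 phenol and the hydrogen-bonded C2 phenol, so the primary bromide should be attacked by the carboxylate alone and the ester should form without protection of the catechol.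

Step 2
Reactants: 3 hex-5-en-1-yl 2,3-dihydroxybenzoate; 4 octadec-1-ene
Product: 5 (E)-docos-5-en-1-yl 2,3-dihydroxybenzoate
Conditions: 4 (4 equiv), Grubbs II [(H2IMes)(PCy3)Cl2Ru=CHPh] (3 mol %), 1,4-benzoquinone (10 mol %), CH2Cl2, 40 °C, argon sweep
Reagents that add atoms: none
Why: Olefin cross-metathesis by the metal carbene/metallacyclobutane mechanism: the ruthenium benzylidene is converted into alkylidenes of 3 and 4, and [2+2] cycloaddition/cycloreversion joins C5 of the hexenyl ester to C2 of octadec-1-ene as the new C5=C6 bond, while the two terminal CH2 groups leave as ethene, which is swept out and drives the equilibrium. The closest known reaction type is the cross-metathesis of two unhindered terminal (type I) olefins with second-generation ruthenium carbenes, which tolerate esters and free phenols. No ring is closed and no stereocentre is formed; the alkene is expected as an E-rich E/Z mixture, which is of no consequence because step 3 saturates it. The first selectivity needed is cross- over self-metathesis: both partners are type I olefins and the distribution is statistical, so the cheap olefin 4 is used in fourfold excess, and the homodimer of 3 is itself a substrate that secondary metathesis with 4 should return to 5. The second is that no double-bond migration precedes metathesis, since that would shorten or lengthen the chain by one carbon; the mild temperature and the hydride scavenger 1,4-benzoquinone are meant to secure this. The substrate helps in two ways: its C2 hydroxyl is tied up in a hydrogen bond to the ester carbonyl, which lowers the tendency of the catechol to chelate ruthenium, and its polarity should let silica gel separate 5 from octadecene and its hydrocarbon dimer.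

Step 3
Reactants: 5 (E)-docos-5-en-1-yl 2,3-dihydroxybenzoate
Product: 6 Gentiside J (docosyl 2,3-dihydroxybenzoate)
Conditions: H2 (1 atm), 10% Pd/C, EtOAc, rt
Reagents that add atoms: none
Why: Heterogeneous catalytic hydrogenation adds H2 across the 1,2-disubstituted C5=C6 bond, E and Z isomers converge on the same saturated chain, and the non-benzylic ester C–O bond, the arene and the phenols should be inert to Pd/C at 1 atm and room temperature.

Compound list
1 | 2,3-dihydroxybenzoic acid | OC(=O)c1cccc(O)c1O | starting material
2 | 6-bromohex-1-ene | C=CCCCCBr | starting material
3 | hex-5-en-1-yl 2,3-dihydroxybenzoate | C=CCCCCOC(=O)c1cccc(O)c1O | intermediate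
4 | octadec-1-ene | CCCCCCCCCCCCCCCCC=C | starting material
5 | (E)-docos-5-en-1-yl 2,3-dihydroxybenzoate (E isomer drawn; any Z isomer is carried along and converges in step 3) | CCCCCCCCCCCCCCCC/C=C/CCCCOC(=O)c1cccc(O)c1O | intermediate
6 | Gentiside J, docosyl 2,3-dihydroxybenzoate | CCCCCCCCCCCCCCCCCCCCCCOC(=O)c1cccc(O)c1O | target

Total step count: 3
Longest linear sequence: 3 steps (1 → 3 → 5 → 6)

Steps most likely to fail

1. Step 2 (key step). The free catechol may chelate the ruthenium carbene and stall turnover, on top of statistical self-metathesis, so that conversion of the limiting olefin stops early. The fallback masks the catechol before metathesis and unmasks it in the final reduction. Setting out from 3, both phenols would be benzylated (BnBr, K2CO3, DMF) to give hex-5-en-1-yl 2,3-bis(benzyloxy)benzoate F1. Cross-metathesis of F1 with 4 under the conditions of step 2 should give (E)-docos-5-en-1-yl 2,3-bis(benzyloxy)benzoate F2. Hydrogenation over Pd/C (H2, EtOAc/EtOH) would then saturate C5=C6 and cleave both benzyl ethers in the same operation, so the fallback comes back to the route at 6 and bypasses 5.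

2. Step 1. Partial deprotonation of the C3 phenol may lead to competing ether formation, or the substitution may be sluggish. The fallback replaces SN2 at the alkyl halide by acyl substitution at the carboxyl carbon. Setting out from 1, acid-catalysed Fischer esterification with hex-5-en-1-ol (cat. p-TsOH, toluene, reflux with azeotropic removal of water), under which the phenols are not nucleophilic enough to compete, comes back to the route at 3. This detour makes no new compound (F0).

3. Step 3. Ruthenium residues or adsorption of the catechol may poison the palladium surface, leaving saturation incomplete. The fallback is a metal-free transfer of H2. Setting out from 5, diimide reduction (p-toluenesulfonyl hydrazide, NaOAc, THF–H2O, reflux, N2) comes back to the route at 6. This detour makes no new compound (F0).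

Further compounds
F1 | step 2 | hex-5-en-1-yl 2,3-bis(benzyloxy)benzoate | C=CCCCCOC(=O)c1cccc(OCc2ccccc2)c1OCc1ccccc1
F2 | step 2 | (E)-docos-5-en-1-yl 2,3-bis(benzyloxy)benzoate | CCCCCCCCCCCCCCCC/C=C/CCCCOC(=O)c1cccc(OCc2ccccc2)c1OCc1ccccc1
F0 | step 1 | none | none
F0 | step 3 | none | none
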